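40.2% of the substrate is left at 1.33 min in Friday's run, charged at 2.8 M, and that reading gives me a first-order rate constant of 0.685 /min. Put back into the same run, it foretells 6.46% at 4.00 min, where Friday's reading is 7.9%. So I go round once more with that later reading and get 0.635 /min, a half-life of 1.09 min.

- Friday's: substrate 2.8 M; run made earlier
- flask: substrate 2.0 M; time 30 min

Friday's run (percent of the substrate charged)

| time / min | target / % | isomer of the product A / % | substrate / % |
|---|---|---|---|
| 1.33 | 49.2 | 6.1 | 40.2 |
| 4.00 | 78.8 | 12.0 | 7.9 |
| 6.00 | 83.8 | 12.0 | 2.6 |
| 10.0 | 85.3 | 11.6 | 0 |
| 15.0 | 85.3 | 13.2 | 0 |
| 20.0 | 83.8 | 12.9 | 0.5 |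
| 25.0 | 83.1 | 11.8 | 0 |

(each reading ± 1 percentage point)

* ratio of target to isomer of the product A at 2.0 s
* ratio of target to isomer of the product A at 1.0 min
* ratio of target to isomer of the product A at 30 min

- the numbers in the tables scatter by 1 percentage point (one standard deviation)
- a reading or a percentage of target counts all its forms, free or not

I carry this half-life over to the new flask at 2.0 M, since a first-order half-life doesn't depend on the charge. At 2.0 s, far shorter than the half-life, hardly any of the substrate in the new flask has reacted, and no reading reaches that time. By 1.0 min about half has reacted. Friday's nearest ratio is 8.07 at 1.33 min, but it rests on 6.1% of isomer of the product A with a scatter of 1 percentage point, so it is loose. The time 30 min is 27.5 half-lives, and Friday's substrate already reads 0% at 10.0 min. From then on, Friday's target and isomer of the product A barely move, so I sum each over those late readings and take their quotient as the late split of Friday's run, a reading from that one run with its scatter: 6.82. I commit to that ratio at all three times, most loosely at 2.0 s.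

The forecast stands a little higher, at 7.2, 7.1 and 6.9, and says: “The ratio is essentially constant from the earliest reading”.

    target ⇌ isomer of the product B (K = 3.00, k = 0.00270 /s)
    crystals ⇌ target, rate k2*(cs2 - [target]) while solid is left; crystals form when [target] > cs2 (solubility = 0.0560 M, k = 0.150 /s)
    substrate → target (k = 0.00990 /s)
    other conformer ⇌ dormant form (K = 0.460, k = 0.0190 /s)
    other conformer → isomer of the product A (k = 0.0210 /s)
    substrate ⇌ other conformer, settled at all times (K = 0.0640)

The new flask gives 7.35, 7.18 and 6.78, all within the forecast's margin, and its last ratio stands at the split of 6.82. Dissolved target has a half-life of 4.3 min towards isomer of the product B at 1.12 min, short against 30 min, yet at 30.0 min this flask holds 78.2% as crystals, counted in target, and 7.03% of isomer of the product B. The neighbour flask at 0.50 M holds the same 12.0% of isomer of the product A, but 49.9% as crystals and 27.0% of isomer of the product B, and its ratio ends at 5.11, below the split.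

(The data are simulated for substances that don't exist; the scatter is artificial.)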